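The closed flask, the dosed flask and the two tanks take the same charge. They differ in what a molecule of intermediate meets at its fork.

| flask | substrate | partner | free catalyst | second catalyst | remark | time |
|---|---|---|---|---|---|---|
| dusk | 20 mM | 1.1 equiv | 5 mol% | 0.05 mol% | run made earlier |  |
| midnight | 28 mM | 1.1 equiv | 5 mol% | 0.05 mol% | run made earlier |  |
| spring | 44 mM | 1.1 equiv | 5 mol% | 0.05 mol% | run made earlier |  |
| dawn | 20 mM | 1.7 equiv | 5 mol% | 0.05 mol% | run made earlier |  |
| Thursday's | 20 mM (fed, over 6.40 min) | 1.10 equiv | 5 mol% | 0.05 mol% | a stirred flask in which substrate is dosed at a steady rate over 6.40 min without added volume, worked up at 8.0 min | 8.0 min |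
| Wednesday's | 20 mM | 1.10 equiv | 5 mol% | 0.05 mol% | everything together in a closed stirred flask, run for 8.0 min | 8.0 min |
| Tuesday's | 20 mM | 1.10 equiv | 5 mol% | 0.05 mol% | a single well-mixed tank run continuously and read at steady state, 24.0 min in it on average |  |
| Saturday's | 20 mM | 1.10 equiv | 5 mol% | 0.05 mol% | a single well-mixed tank run continuously and read at steady state, 8.0 min in it on average |  |

| run | time / min | target / % | side product / % | substrate / % |
|---|---|---|---|---|
| dusk | 1.50 | 3.1 | 2.0 | 86.2 |
| dusk | 3.00 | 7.2 | 5.4 | 75.1 |
| dusk | 5.00 | 13.4 | 8.2 | 65.2 |
| dusk | 6.00 | 17.2 | 10.3 | 60.8 |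
| dusk | 8.00 | 22.4 | 13.3 | 51.9 |
| midnight | 1.33 | 5.1 | 2.1 | 83.4 |
| midnight | 2.50 | 11.2 | 5.3 | 70.9 |
| midnight | 4.00 | 18.8 | 8.7 | 61.1 |
| midnight | 5.00 | 24.2 | 10.1 | 54.5 |
| midnight | 6.00 | 26.9 | 12.7 | 49.7 |
| spring | 0.500 | 3.5 | 0.4 | 88.9 |
| spring | 1.50 | 12.6 | 4.5 | 72.8 |
| spring | 3.00 | 27.5 | 8.1 | 54.7 |
| spring | 5.00 | 41.6 | 12.5 | 38.8 |
| spring | 6.00 | 47.3 | 13.0 | 34.1 |
| dawn | 0.500 | 0.7 | 0.7 | 95.0 |
| dawn | 1.00 | 3.1 | 0.5 | 90.1 |
| dawn | 2.00 | 5.9 | 2.6 | 82.0 |
| dawn | 3.00 | 9.0 | 4.6 | 75.2 |
| dawn | 6.00 | 22.8 | 8.9 | 59.0 |

(scatter of a reading: 0.5 percentage points)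

- a species is counted by the substrate in it: one side product counts as two
- the stated concentrations are those of everything mixed, before any reaction; amounts are the same in each set-up
- the earlier runs were read with a standard deviation of 0.5 percentage points
- reactions considered so far: substrate + free catalyst <-> free catalyst + intermediate; partner + second catalyst + intermediate -> second catalyst + target; substrate + intermediate -> side product
- the feed brings no volume worth counting
- the earlier runs were made in a closed, stirred flask

1. the set-up with the highest share of target in all that became target or side product, at the outlet or at the end ("none" if the first two lie within 2 percentage points) (Thursday's / Wednesday's / Tuesday's / Saturday's / none)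
2. share of target in all that became target or side product, at the outlet or at the end, Thursday's
3. share of target in all that became target or side product, at the outlet or at the end, Wednesday's
4. share of target in all that became target or side product, at the outlet or at the end, Tuesday's
5. share of target in all that became target or side product, at the outlet or at the end, Saturday's

I follow one intermediate. It meets partner and goes to target, or meets substrate and goes to side product. Let a be the substrate standing and b the partner standing, as fractions of the charge. By the listed steps, the odds of target against side product, as counted, are G·b/a. I read G two ways, up to the last reading, with a and b taken midway: the dusk run from its first reading, the dawn run from its second.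

dusk: (19 percentage points / 11 points) × (0.691 / 0.973) = 1.21

dawn: (20 points / 8.4 points) × (0.745 / 1.57) = 1.11

The dusk run holds 1.1 equiv of partner and the dawn run 1.7 equiv, so these are two separate readings. They part by 0.1000, on a dawn side-product gain of 8.4 points read with a scatter of 0.5 points. From the dawn run's first reading the same sum gives 1.31, so G carries that spread. I carry their mean, the fork number, a selectivity factor for second catalyst at 0.05 mol% of 20 mM: G = 1.16.

share at a moment = G·b / (G·b + a)

Wednesday's repeats the dusk run, which reads 62.7%. At its last reading, a = 52% and b = 0.876, so the fork stands at 66.2%. Earlier moments held more substrate. Tuesday's tank works at its outlet composition, with 24.0 min on average against 8.0 min. So I put Tuesday's above 66.2%, which places it ahead of Wednesday's. I do not reckon Thursday's here, so this does not rank Tuesday's against it.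

The forecast says Tuesday's: Thursday's 66.5%, Wednesday's 62.7%, Tuesday's 69.4% (66.5% to 72%), Saturday's 64.3%. Its ground is “Low standing substrate favours target”.

Tuesday's gives 68.4%, the highest, ahead of Thursday's 65.3%, Saturday's 63.2% and Wednesday's 61.9%.

    substrate + free catalyst ⇌ free catalyst + intermediate (K = 0.410, k = 1.90 /M/s)
    partner + second catalyst + intermediate → second catalyst + target (k = 21000 /M²/s)
    substrate + intermediate → side product (k = 0.0920 /M/s)

In Tuesday's tank partner stands at 14.8 mM, so b = 0.738, and the fork number then asks for a = 0.397. Saturday's outlet holds target 18.3%, side product 10.7% and intermediate 9.92%, which leaves a = 61 points and b = 0.917. The fork number turns these into 63.6%, and Saturday's tank gives 63.2%.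

(The readings are simulated for substances that don't exist; noise was put on by code.)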